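**Assumption:** atom numbers (C2–C8a, C1′–C6′) and ring letters A, B, C are those of the isoflavone. Compounds 1, 2, 6, 13 and 14 are taken as purchasable; ynol ether 16 is treated as a reagent that has to be made (step 8).

## Analysis of the target

Piscerythrinetin (22) is an isoflavone. Its benzo ring A (C4a, C5, C6, C7, C8, C8a) carries hydroxyl groups on C5 and C7. The 4-pyranone ring C (O1, C2–H, C3, C4=O) carries the aryl ring B on C3. Ring B has methoxy groups on C3′ and C4′ and a prenyl (3-methylbut-2-en-1-yl) chain on C5′. There is no stereocentre, so every difficulty is one of regiochemistry and functional-group tolerance. The prenyl alkene does not tolerate strong protic acid, hydrogen halides, electrophilic halogen or hydrogenation, and the pyranone opens when hydroxide or amines add to C2. The two free phenols of ring A stand beside two methyl ethers of ring B, so a closing global demethylation is excluded and the ring A oxygens must arrive already differentiated from those of ring B. Ring B is 1,3,4,5-tetrasubstituted, with the prenyl group meta to the bond to C3, a position that electrophilic substitution of a veratrole does not reach. The strategy rests on ring A: it is a resorcinol with oxygen on C5 and C7 and hydrogen on C6 and C8, fused through C4a–C8a to a double bond of ring C. This alternating pattern is what a vinylketene (the pyranone C=C as the vinyl unit) and an oxygen-substituted alkyne assemble.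

## Retrosynthetic reasoning

**22 to 21.** The O–Si bond at C7 is cut last. The C7 oxygen enters as a triisopropylsilyl ether during ring construction, and fluoride removes it without touching the prenyl chain, the methyl ethers or ring C. The C5 hydroxyl needs no protection at any stage.

**21 to 12 and 16.** Ring A is taken apart at C5–C6, C7–C8 and C4a–C5. Cutting here and nowhere else leaves ring C and the fully substituted ring B intact. It also avoids having to distinguish the oxygens of a phloroglucinol. In the forward direction diazoketone 12 must rearrange to a ketene. This ketene must add ynol ether 16 with the unsubstituted alkyne carbon on the ketene carbonyl carbon. The four-membered ring must open, and the resulting dienylketene must close onto pyranone C3. The ketene oxygen then becomes the C5 hydroxyl and the siloxy group lands on C7.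

**12 to 10 (through 11).** The bond between the ketone carbon (future C5) and the diazo carbon (future C8) is cut. It is formed by acylating a diazoalkane with acid chloride 11. The carboxyl carbon at pyranone C2 is already present in the starting pyranone, so no carbon–carbon bond to the ring has to be made.

**10 to 9, then 9 to 8 and 5.** After ester hydrolysis the C3–C1′ bond is cut. The enolic oxygen at pyranone C5 is a ready handle: as triflate 8 it couples with arylboronate 5. This is convergent and brings ring B in complete, so no prenylation or methylation is needed on the heterocycle.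

**8 to 7 to 6.** Triflation and esterification lead back to comenic acid 6, which holds the pyranone, the carboxyl carbon and the oxygen handle in the right places.

**5 to 4, then 4 to 1 and 2.** The C1′–B bond is cut to a C–H bond. In arene 4 this is the only aromatic C–H with no ortho substituent, so a sterically governed C–H borylation finds it. The C5′–CH2 bond is then cut to veratrole 1 and prenyl bromide 2. The methoxy groups of 1 direct lithiation to the adjacent carbon, which gives the contiguous 3′,4′,5′ pattern in two steps.

**16 to 13 and 14.** The O–Si bond and the alkyne C–C bond are cut. Ethyl formate 13 is homologated by one carbon to ynolate 15, and triflate 14 silylates it on oxygen.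

## Alternatives that were turned down

**Alternative 1:** The C3–C4 bond is cut. In the forward step an N-heterocyclic carbene turns the aldehyde of keto-aldehyde A1 into an acyl anion equivalent, which adds to the tethered aryl ketone and closes ring C as 3-hydroxychromanone A2.
- For it: the benzoin step is catalytic, thermal and avoids diazo compounds and light. On operational simplicity of the key step it is stronger than the chosen route.
- Against it: A2 is at the wrong oxidation level. Water must be lost across C2–C3, where the C2 hydrogens are not acidic and the C3 cation would sit next to a carbonyl, so the elimination needs activation or acid. The stereocentre made at C3 is thrown away. Two methoxymethyl ethers must then be removed with acid in the presence of the prenyl alkene. A1 needs a selectively protected trioxygenated benzaldehyde and an α-halo ketone made next to a prenyl group, which lengthens the linear sequence.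
- Comparison: the chosen route instead delivers the aromatic oxidation level directly, with C5–OH free and C7–O protected by a group that fluoride removes.

**Alternative 2:** Ring B is built instead of ring A, by cutting C1′–C2′ and C5′–C6′. Stille coupling of vinylstannane A3 with chlorocyclobutenone A4 gives a 4-vinylcyclobutenone. This opens thermally to a dienylketene and closes to phenol A5.
- For it: the cascade is purely thermal and the two adjacent methoxy groups come straight from the four-membered ring. It shares the electrocyclic logic of the chosen route without photochemistry and is at least as well precedented.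
- Against it: the ketene oxygen ends up on C5′, which in the target carries carbon. A5 therefore needs triflation and an allyl-type cross-coupling with a prenyl-metal reagent, in which attack through either end of the allyl unit competes. Ring A must be made beforehand with two protecting groups, which again come off with acid.
- Comparison: in the chosen route the oxygen set by the ketene is wanted where it lands (C5–OH), so no atom has to be exchanged after the annulation.

**Alternative 3:** O1–C8a and C4–C4a are cut. Fluoride releases an aryne from silyl triflate A6. The enol oxygen of hydroxyacrylate A7 adds at C8a, and the aryl anion at C4a closes onto the ester to give the protected isoflavone A8.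
- For it: this is the most convergent of the three, forms ring C in one mild step, and the alkoxy group next to C4a directs the nucleophile to C8a. On convergence it equals the chosen route.
- Against it: the enol of a β-formyl ester is ambident. Arynes usually bond to the carbon of such partners and insert into the C–C bond, so O-arylation followed by acyl capture is the less likely course. A6 takes several steps from a trioxygenated benzene, and the final acid deprotection again meets the prenyl group.
- Comparison: the chosen route puts its risk into a cascade whose regiochemistry is fixed by the polarity of the ynol ether, not by a competition between two nucleophilic sites, and it ends with a desilylation.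

Key step: step 9

## Route

Step 1
Reactants: 1 veratrole (1,2-dimethoxybenzene); 2 prenyl bromide (1-bromo-3-methylbut-2-ene)
Product: 4 1,2-dimethoxy-3-(3-methylbut-2-en-1-yl)benzene, via aryllithium 3 (not isolated)
Conditions: n-BuLi, TMEDA, Et2O, 0 °C to rt; CuI (10 mol %), then 2, −78 °C to rt
Reagents that add atoms: none
Why: Directed ortho-metalation of veratrole next to a methoxy group gives (2,3-dimethoxyphenyl)lithium 3; copper-catalysed allylic substitution on the primary bromide should occur at the unhindered CH2 terminus and give the prenyl, not the reverse-prenyl, arene.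

Step 2
Reactants: 4 1,2-dimethoxy-3-(3-methylbut-2-en-1-yl)benzene
Product: 5 2-[3,4-dimethoxy-5-(3-methylbut-2-en-1-yl)phenyl]-4,4,5,5-tetramethyl-1,3,2-dioxaborolane
Conditions: B2pin2 (1.0 equiv), [Ir(OMe)(cod)]2 (1.5 mol %), 4,4′-di-tert-butyl-2,2′-bipyridine (3 mol %), THF, 50 °C
Reagents that add atoms: bis(pinacolato)diboron, CC1(C)OB(OC1(C)C)B1OC(C)(C)C(C)(C)O1
Why: Iridium-catalysed aromatic C–H borylation is governed by sterics, and in this 1,2,3-trisubstituted benzene only the C–H para to the central methoxy group has no ortho substituent; the hindered trisubstituted alkene should react far more slowly than this open aryl C–H bond.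

Step 3
Reactants: 6 comenic acid (5-hydroxy-4-oxo-4H-pyran-2-carboxylic acid)
Product: 7 methyl 5-hydroxy-4-oxo-4H-pyran-2-carboxylate
Conditions: MeOH, H2SO4 (cat.), reflux
Reagents that add atoms: methanol, CO
Why: Fischer esterification; the enolic hydroxyl and the pyranone are inert to acidic methanol.

Step 4
Reactants: 7 methyl 5-hydroxy-4-oxo-4H-pyran-2-carboxylate
Product: 8 methyl 4-oxo-5-(trifluoromethylsulfonyloxy)-4H-pyran-2-carboxylate
Conditions: Tf2O, pyridine, CH2Cl2, −10 to 0 °C
Reagents that add atoms: trifluoromethanesulfonic anhydride, O=S(=O)(OS(=O)(=O)C(F)(F)F)C(F)(F)F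
Why: O-Sulfonylation of the acidic enol of a 3-hydroxy-4-pyranone gives an alkenyl triflate that the adjacent carbonyl activates for oxidative addition.

Step 5
Reactants: 8 methyl 4-oxo-5-(trifluoromethylsulfonyloxy)-4H-pyran-2-carboxylate; 5 2-[3,4-dimethoxy-5-(3-methylbut-2-en-1-yl)phenyl]-4,4,5,5-tetramethyl-1,3,2-dioxaborolane
Product: 9 methyl 5-[3,4-dimethoxy-5-(3-methylbut-2-en-1-yl)phenyl]-4-oxo-4H-pyran-2-carboxylate
Conditions: Pd(dppf)Cl2 (5 mol %), K3PO4, 1,4-dioxane/H2O (20:1), 70 °C
Reagents that add atoms: none
Why: Suzuki–Miyaura coupling; the electron-poor alkenyl triflate adds quickly to zerovalent palladium, and a phosphate base with little water limits triflate hydrolysis and pyranone opening. Partial ester hydrolysis would do no harm, since the acid is the next intermediate.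

Step 6
Reactants: 9 methyl 5-[3,4-dimethoxy-5-(3-methylbut-2-en-1-yl)phenyl]-4-oxo-4H-pyran-2-carboxylate
Product: 10 5-[3,4-dimethoxy-5-(3-methylbut-2-en-1-yl)phenyl]-4-oxo-4H-pyran-2-carboxylic acid
Conditions: LiOH, THF/H2O (3:1), 0 °C; then 1 M HCl to pH 3
Reagents that add atoms: lithium hydroxide, [Li+].[OH-]
Why: Saponification; the ester on pyranone C2 is strongly activated, so hydroxide should attack the acyl carbon faster than it adds to the ring at 0 °C, and the brief cold acidification leaves the prenyl alkene untouched.

Step 7
Reactants: 10 5-[3,4-dimethoxy-5-(3-methylbut-2-en-1-yl)phenyl]-4-oxo-4H-pyran-2-carboxylic acid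
Product: 12 2-diazo-1-{5-[3,4-dimethoxy-5-(3-methylbut-2-en-1-yl)phenyl]-4-oxo-4H-pyran-2-yl}ethan-1-one, via acid chloride 11 (not isolated)
Conditions: 1-chloro-N,N,2-trimethylprop-1-en-1-amine, CH2Cl2, 0 °C to rt; then CH2N2 (1.5 equiv), Et3N, Et2O/CH2Cl2, −20 to 0 °C
Reagents that add atoms: diazomethane, C=[N+]=[N-]; 1-chloro-N,N,2-trimethylprop-1-en-1-amine, CC(C)=C(Cl)N(C)C (chlorine, in 11 only)
Why: The chloroenamine makes the acid chloride under neutral conditions, so no hydrogen chloride is free to add to the prenyl alkene; acylation of diazomethane (first stage of the Arndt–Eistert sequence) with triethylamine as acid acceptor needs only a small excess of the dipole, which together with the low temperature should hold back its cycloaddition to the pyranone double bond.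

Step 8
Reactants: 13 ethyl formate; 14 triisopropylsilyl trifluoromethanesulfonate
Product: 16 (triisopropylsilyloxy)acetylene, via lithium ethynolate 15 (not isolated)
Conditions: CH2Br2, LiTMP, THF, −78 °C; 13; LiHMDS, then n-BuLi, −78 °C to rt; then 14, −78 to 0 °C
Reagents that add atoms: dibromomethane, BrCBr
Why: Kowalski ester homologation applied to a formate: dibromomethyllithium adds to the ester, bromine–lithium exchange and deprotonation give an α-bromo enolate carbenoid, and a 1,2-hydrogen shift gives ynolate 15. The bulky silyl triflate should silylate the ynolate on oxygen, as in the known preparation of 1-(triisopropylsilyloxy)alkynes.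

Step 9
Reactants: 12 2-diazo-1-{5-[3,4-dimethoxy-5-(3-methylbut-2-en-1-yl)phenyl]-4-oxo-4H-pyran-2-yl}ethan-1-one; 16 (triisopropylsilyloxy)acetylene
Product: 21 5-hydroxy-3-[3,4-dimethoxy-5-(3-methylbut-2-en-1-yl)phenyl]-7-(triisopropylsilyloxy)-4H-chromen-4-one, via pyranonylketene 17 (not isolated), via cyclobutenone 18 (not isolated), via dienylketene 19 (not isolated), via cyclohexadienone 20 (not isolated)
Conditions: 16 (3 equiv), ClCH2CH2Cl (0.05 M, degassed), hν (300–365 nm, Pyrex), rt; then 80 °C
Reagents that add atoms: none
Why: Irradiation expels dinitrogen from 12, and the Wolff shift moves pyranone C2 (future C8a) onto the diazo carbon (future C8) to give ketene 17, whose carbonyl carbon becomes C5. The polarised ynol ether 16 then adds across the ketene C=C in a (2+2) cycloaddition, its nucleophilic unsubstituted carbon bonding to the ketene carbonyl carbon (C5–C6) and its oxygen-bearing carbon to the former diazo carbon (C7–C8), to give cyclobutenone 18. On heating, 18 opens by reversible 4π electrocyclic cleavage of the C5–C8 bond to dienylketene 19; only the isomer with the pyranonyl group turned inward can go on, and the other returns to 18. Ring A closes by thermal disrotatory 6π electrocyclization between the ketene carbon and pyranone C3 (C4a–C5) to give dienone 20, whose C4a hydrogen lies between two carbonyl groups and shifts at once to oxygen, giving phenol 21 with gain of aromaticity and a C5–OH to C4=O hydrogen bond. The closest known reaction type is the Danheiser benzannulation in its photochemical Wolff form, in which aryl, heteroaryl and vinyl diazoketones react with silyl ynol ethers to give resorcinol monosilyl ethers of the same oxygen pattern. No stereocentre remains in 21; those of 18 and 20 are transient and are erased by ring opening and tautomerisation. The step needs the right orientation in the cycloaddition, which the donor oxygen of 16 secures, and closure at a single site, which is secured because C3 is the only pyranone carbon conjugated with and within reach of the ketene. It also needs chemoselectivity, secured by the excess of the strongly ketenophilic ynol ether over the unactivated prenyl alkene and by long-wavelength light, which spares the pyranone chromophore.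

Step 10
Reactants: 21 5-hydroxy-3-[3,4-dimethoxy-5-(3-methylbut-2-en-1-yl)phenyl]-7-(triisopropylsilyloxy)-4H-chromen-4-one
Product: 22 piscerythrinetin, 5,7-dihydroxy-3-[3,4-dimethoxy-5-(3-methylbut-2-en-1-yl)phenyl]-4H-chromen-4-one
Conditions: TBAF, AcOH, THF, 0 °C
Reagents that add atoms: none
Why: Fluoride cleaves the aryl silyl ether at the acidic C7 oxygen; acetic acid buffers the phenoxide so that ring C is not exposed to strong base, and the methyl ethers and the prenyl group are inert.

## Compound list

1 | veratrole (1,2-dimethoxybenzene) | COc1ccccc1OC | starting material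
2 | prenyl bromide (1-bromo-3-methylbut-2-ene) | CC(C)=CCBr | starting material
3 | (2,3-dimethoxyphenyl)lithium | [Li]c1cccc(OC)c1OC | intermediate
4 | 1,2-dimethoxy-3-(3-methylbut-2-en-1-yl)benzene | COc1cccc(CC=C(C)C)c1OC | intermediate
5 | 2-[3,4-dimethoxy-5-(3-methylbut-2-en-1-yl)phenyl]-4,4,5,5-tetramethyl-1,3,2-dioxaborolane | COc1cc(B2OC(C)(C)C(C)(C)O2)cc(CC=C(C)C)c1OC | intermediate
6 | comenic acid (5-hydroxy-4-oxo-4H-pyran-2-carboxylic acid) | O=C(O)c1cc(=O)c(O)co1 | starting material
7 | methyl 5-hydroxy-4-oxo-4H-pyran-2-carboxylate | COC(=O)c1cc(=O)c(O)co1 | intermediate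
8 | methyl 4-oxo-5-(trifluoromethylsulfonyloxy)-4H-pyran-2-carboxylate | COC(=O)c1cc(=O)c(OS(=O)(=O)C(F)(F)F)co1 | intermediate
9 | methyl 5-[3,4-dimethoxy-5-(3-methylbut-2-en-1-yl)phenyl]-4-oxo-4H-pyran-2-carboxylate | COC(=O)c1cc(=O)c(-c2cc(OC)c(OC)c(CC=C(C)C)c2)co1 | intermediate
10 | 5-[3,4-dimethoxy-5-(3-methylbut-2-en-1-yl)phenyl]-4-oxo-4H-pyran-2-carboxylic acid | OC(=O)c1cc(=O)c(-c2cc(OC)c(OC)c(CC=C(C)C)c2)co1 | intermediate
11 | 5-[3,4-dimethoxy-5-(3-methylbut-2-en-1-yl)phenyl]-4-oxo-4H-pyran-2-carbonyl chloride | O=C(Cl)c1cc(=O)c(-c2cc(OC)c(OC)c(CC=C(C)C)c2)co1 | intermediate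
12 | 2-diazo-1-{5-[3,4-dimethoxy-5-(3-methylbut-2-en-1-yl)phenyl]-4-oxo-4H-pyran-2-yl}ethan-1-one | [N-]=[N+]=CC(=O)c1cc(=O)c(-c2cc(OC)c(OC)c(CC=C(C)C)c2)co1 | intermediate
13 | ethyl formate | CCOC=O | starting material
14 | triisopropylsilyl trifluoromethanesulfonate | CC(C)[Si](OS(=O)(=O)C(F)(F)F)(C(C)C)C(C)C | starting material
15 | lithium ethynolate | [Li+].[O-]C#C | intermediate
16 | (triisopropylsilyloxy)acetylene | C#CO[Si](C(C)C)(C(C)C)C(C)C | intermediate
17 | 2-{5-[3,4-dimethoxy-5-(3-methylbut-2-en-1-yl)phenyl]-4-oxo-4H-pyran-2-yl}ethen-1-one (pyranonylketene) | O=C=Cc1cc(=O)c(-c2cc(OC)c(OC)c(CC=C(C)C)c2)co1 | intermediate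
18 | 4-{5-[3,4-dimethoxy-5-(3-methylbut-2-en-1-yl)phenyl]-4-oxo-4H-pyran-2-yl}-3-(triisopropylsilyloxy)cyclobut-2-en-1-one (racemic) | O=C1C=C(O[Si](C(C)C)(C(C)C)C(C)C)C1c1cc(=O)c(-c2cc(OC)c(OC)c(CC=C(C)C)c2)co1 | intermediate
19 | 4-{5-[3,4-dimethoxy-5-(3-methylbut-2-en-1-yl)phenyl]-4-oxo-4H-pyran-2-yl}-3-(triisopropylsilyloxy)buta-1,3-dien-1-one (3E isomer, ketenyl and pyranonyl groups cis) | O=C=C/C(O[Si](C(C)C)(C(C)C)C(C)C)=C\c1cc(=O)c(-c2cc(OC)c(OC)c(CC=C(C)C)c2)co1 | intermediate
20 | 3-[3,4-dimethoxy-5-(3-methylbut-2-en-1-yl)phenyl]-7-(triisopropylsilyloxy)-4aH-chromene-4,5-dione (racemic) | O=C1C=C(O[Si](C(C)C)(C(C)C)C(C)C)C=C2OC=C(-c3cc(OC)c(OC)c(CC=C(C)C)c3)C(=O)C12 | intermediate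
21 | 5-hydroxy-3-[3,4-dimethoxy-5-(3-methylbut-2-en-1-yl)phenyl]-7-(triisopropylsilyloxy)-4H-chromen-4-one | COc1cc(-c2coc3cc(O[Si](C(C)C)(C(C)C)C(C)C)cc(O)c3c2=O)cc(CC=C(C)C)c1OC | intermediate
22 | piscerythrinetin, 5,7-dihydroxy-3-[3,4-dimethoxy-5-(3-methylbut-2-en-1-yl)phenyl]-4H-chromen-4-one | COc1cc(-c2coc3cc(O)cc(O)c3c2=O)cc(CC=C(C)C)c1OC | target

## Step count and least certain steps

Total: 10 steps. Longest linear sequence: 7 steps (3, 4, 5, 6, 7, 9, 10 from comenic acid 6; equally 1, 2, 5, 6, 7, 9, 10 from veratrole 1).

**Step 9 (key step).**
- Risk: photodecomposition of the pyranone chromophore and of the light- and acid-sensitive ynol ether may compete with the Wolff rearrangement. The sequence may also stall at the cyclobutenone, because outward rotation of the pyranonyl group on ring opening gives a ketene that cannot cyclise. The ketene may also acylate the product phenol.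
- Fallback: make the same ketene without light. From diazoketone 12, a silver-catalysed Wolff rearrangement in aqueous THF (PhCO2Ag, Et3N; Arndt–Eistert homologation) should give 2-{5-[3,4-dimethoxy-5-(3-methylbut-2-en-1-yl)phenyl]-4-oxo-4H-pyran-2-yl}acetic acid F1. The neutral chloroenamine of step 7 converts it into the acid chloride F2. Slow addition of triethylamine to F2 and 16 at 0 °C generates ketene 17 by dehydrochlorination in the dark. Its cycloadduct 18 is then isolated and heated in toluene at 80–110 °C. The route is rejoined at 21.

**Step 8.**
- Risk: a second addition of the carbenoid to the very electrophilic formate, metalation of the terminal ynolate followed by silylation on carbon, and loss of the volatile product on isolation.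
- Fallback: form the C–O bond by oxidation instead of homologation. Acetylene F3 is lithiated with n-BuLi in THF at −78 °C to lithium acetylide F4. This is oxygenated with lithium tert-butyl peroxide (from t-BuOOH and LiHMDS) to ynolate 15 and silylated with 14. The fallback sets out from triflate 14 and rejoins the route at 15 and then 16.

**Step 7.**
- Risk: dipolar cycloaddition of diazomethane to the acyl-activated C=C bond of the pyranone, giving pyrazolines, and capture of the diazonium intermediate by chloride.
- Fallback: avoid diazomethane by diazo transfer. Acid chloride 11 is converted with N,O-dimethylhydroxylamine hydrochloride and pyridine into the N-methoxy-N-methylamide F5. MeMgBr at −78 °C gives the methyl ketone F6. Its lithium enolate (LiHMDS) is trifluoroacetylated with 2,2,2-trifluoroethyl trifluoroacetate to the diketone F7, which is not isolated. Methanesulfonyl azide, Et3N and water in MeCN then effect detrifluoroacetylative diazo transfer. The route is rejoined at 12.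

**Step 2.**
- Risk: reaction of the iridium boryl and hydride species at the prenyl alkene (hydroboration, vinylic borylation or migration of the double bond into conjugation), and minor borylation next to a methoxy group.
- Fallback: install boron from a halide. 4-Bromo-2-methoxyphenol F8 is iodinated ortho to the hydroxyl (N-iodosuccinimide) to 4-bromo-2-iodo-6-methoxyphenol F9 and methylated (MeI, K2CO3) to 5-bromo-1-iodo-2,3-dimethoxybenzene F10. Selective iodine–magnesium exchange (i-PrMgCl·LiCl, −20 °C) and copper-catalysed allylation (CuI) with prenyl bromide 2 give 5-bromo-1,2-dimethoxy-3-(3-methylbut-2-en-1-yl)benzene F11. Miyaura borylation (B2pin2, Pd(dppf)Cl2, KOAc, dioxane, 80 °C) rejoins the route at 5. The fallback sets out from prenyl bromide 2.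

**Step 5.**
- Risk: base-induced cleavage of the triflate S–O bond and opening of the pyranone ring may outrun transmetalation, and the boronate may undergo protodeboronation.
- Fallback: couple without base. Bromide F11 (from the fallback to step 2) is lithiated with n-BuLi at −78 °C and transmetalated with ZnCl2 to [3,4-dimethoxy-5-(3-methylbut-2-en-1-yl)phenyl]zinc chloride F12. Negishi coupling with triflate 8 (Pd(PPh3)4, THF, rt to 50 °C) should give 9. The fallback sets out from triflate 8 and rejoins the route at 9.

## Further compounds

F1 | step 9 | 2-{5-[3,4-dimethoxy-5-(3-methylbut-2-en-1-yl)phenyl]-4-oxo-4H-pyran-2-yl}acetic acid | OC(=O)Cc1cc(=O)c(-c2cc(OC)c(OC)c(CC=C(C)C)c2)co1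
F2 | step 9 | 2-{5-[3,4-dimethoxy-5-(3-methylbut-2-en-1-yl)phenyl]-4-oxo-4H-pyran-2-yl}acetyl chloride | O=C(Cl)Cc1cc(=O)c(-c2cc(OC)c(OC)c(CC=C(C)C)c2)co1
F3 | step 8 | acetylene | C#C
F4 | step 8 | lithium acetylide | [Li]C#C
F5 | step 7 | 5-[3,4-dimethoxy-5-(3-methylbut-2-en-1-yl)phenyl]-N-methoxy-N-methyl-4-oxo-4H-pyran-2-carboxamide | CON(C)C(=O)c1cc(=O)c(-c2cc(OC)c(OC)c(CC=C(C)C)c2)co1
F6 | step 7 | 2-acetyl-5-[3,4-dimethoxy-5-(3-methylbut-2-en-1-yl)phenyl]-4H-pyran-4-one | CC(=O)c1cc(=O)c(-c2cc(OC)c(OC)c(CC=C(C)C)c2)co1
F7 | step 7 | 1-{5-[3,4-dimethoxy-5-(3-methylbut-2-en-1-yl)phenyl]-4-oxo-4H-pyran-2-yl}-4,4,4-trifluorobutane-1,3-dione | O=C(CC(=O)C(F)(F)F)c1cc(=O)c(-c2cc(OC)c(OC)c(CC=C(C)C)c2)co1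
F8 | step 2 | 4-bromo-2-methoxyphenol | COc1cc(Br)ccc1O
F9 | step 2 | 4-bromo-2-iodo-6-methoxyphenol | COc1cc(Br)cc(I)c1O
F10 | step 2 | 5-bromo-1-iodo-2,3-dimethoxybenzene | COc1cc(Br)cc(I)c1OC
F11 | step 2 | 5-bromo-1,2-dimethoxy-3-(3-methylbut-2-en-1-yl)benzene | COc1cc(Br)cc(CC=C(C)C)c1OC
F12 | step 5 | [3,4-dimethoxy-5-(3-methylbut-2-en-1-yl)phenyl]zinc chloride | Cl[Zn]c1cc(OC)c(OC)c(CC=C(C)C)c1
A1 | alternative 1 | 2-{2-[3,4-dimethoxy-5-(3-methylbut-2-en-1-yl)phenyl]-2-oxoethoxy}-4,6-bis(methoxymethoxy)benzaldehyde | O=Cc1c(OCOC)cc(OCOC)cc1OCC(=O)c1cc(OC)c(OC)c(CC=C(C)C)c1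
A2 | alternative 1 | 3-hydroxy-3-[3,4-dimethoxy-5-(3-methylbut-2-en-1-yl)phenyl]-5,7-bis(methoxymethoxy)chroman-4-one (racemic) | COCOc1cc(OCOC)c2c(c1)OCC(O)(c1cc(OC)c(OC)c(CC=C(C)C)c1)C2=O
A3 | alternative 2 | 5,7-bis(methoxymethoxy)-3-[1-(tributylstannyl)ethenyl]-4H-chromen-4-one | COCOc1cc(OCOC)c2c(c1)occ(C(=C)[Sn](CCCC)(CCCC)CCCC)c2=O
A4 | alternative 2 | 4-chloro-2,3-dimethoxycyclobut-2-en-1-one | COC1=C(OC)C(Cl)C1=O
A5 | alternative 2 | 3-(3-hydroxy-4,5-dimethoxyphenyl)-5,7-bis(methoxymethoxy)-4H-chromen-4-one | COCOc1cc(OCOC)c2c(c1)occ(-c1cc(O)c(OC)c(OC)c1)c2=O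
A6 | alternative 3 | 3,5-bis(methoxymethoxy)-2-(trimethylsilyl)phenyl trifluoromethanesulfonate | COCOc1cc(OCOC)c([Si](C)(C)C)c(OS(=O)(=O)C(F)(F)F)c1
A7 | alternative 3 | methyl 2-[3,4-dimethoxy-5-(3-methylbut-2-en-1-yl)phenyl]-3-hydroxyprop-2-enoate | COC(=O)C(=CO)c1cc(OC)c(OC)c(CC=C(C)C)c1
A8 | alternative 3 | 5,7-bis(methoxymethoxy)-3-[3,4-dimethoxy-5-(3-methylbut-2-en-1-yl)phenyl]-4H-chromen-4-one | COCOc1cc(OCOC)c2c(c1)occ(-c1cc(OC)c(OC)c(CC=C(C)C)c1)c2=O
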